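**Strategy.** The plan rests on cutting the C4a–C8a bond of ring A in flavone unit 1 (the unit whose ring B carries the ether oxygen) back to an open polyketide chain. Ring A carries oxygen on C5, C7 and C8a in a 1,3,5-pattern with the C4 acyl carbon on C4a, so one intramolecular Claisen condensation of a methyl 9-aryl-3,5,7,9-tetraoxononanoate should forge the whole phloroglucinol ring and leave the aryl 1,3-diketone ready to close ring C. The precursor already holds the diaryl ether and a benzyl/methyl-protected ring A of unit 2; flavone unit 2 is then grown on that ring by standard acetophenone chemistry.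

Key step: step 6

Remark: the poly-β-carbonyl compounds 8 to 11 and 17 are written as keto tautomers although they should exist mainly as enols (11 partly as its cyclic hemiketal); heptane-2,4,6-trione is taken as a purchasable compound.

**Step 1**
Reactants: 1 2-hydroxy-4,6-dimethoxybenzaldehyde
Product: 2 2-(benzyloxy)-4,6-dimethoxybenzaldehyde
Conditions: BnBr, K2CO3, DMF, 60 °C
Reagents that add atoms: benzyl bromide, BrCc1ccccc1
Why: Williamson O-alkylation of the only acidic site should cap the oxygen that later becomes O1 of unit 2 with a group removable by hydrogenolysis.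

**Step 2**
Reactants: 2 2-(benzyloxy)-4,6-dimethoxybenzaldehyde
Product: 4 2-(benzyloxy)-4,6-dimethoxyphenol, via aryl formate 3 (not isolated)
Conditions: mCPBA, CH2Cl2, 0 °C to rt; aq. NaHCO3 wash; then K2CO3 (cat.), MeOH, rt
Reagents that add atoms: mCPBA, O=C(OO)c1cccc(Cl)c1
Why: In this Baeyer–Villiger (Dakin-type) oxidation the electron-rich trialkoxyaryl group should migrate in preference to hydrogen, and methanolysis of the formate should free the phenol.

**Step 3**
Reactants: 4 2-(benzyloxy)-4,6-dimethoxyphenol; 5 methyl 4-fluorobenzoate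
Product: 6 methyl 4-[2-(benzyloxy)-4,6-dimethoxyphenoxy]benzoate
Conditions: Cs2CO3, DMSO, 100 °C, N2
Reagents that add atoms: none
Why: Nucleophilic aromatic substitution (addition–elimination) of fluoride para to the ester by the caesium phenoxide should give the diaryl ether, with air excluded to protect the electron-rich phenoxide.

**Step 4**
Reactants: 6 methyl 4-[2-(benzyloxy)-4,6-dimethoxyphenoxy]benzoate; 7 heptane-2,4,6-trione
Product: 8 1-{4-[2-(benzyloxy)-4,6-dimethoxyphenoxy]phenyl}octane-1,3,5,7-tetrone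
Conditions: 7 (2 equiv), LiN(i-Pr)2 (6 equiv), THF, 0 °C; then 6, 0 °C to rt; cold dil. HCl
Reagents that add atoms: none
Why: In this crossed Claisen acylation the triketone trianion should react at its most basic terminal carbanion with the non-enolisable ester, the second equivalent of trianion absorbing the proton of the new methylene group.

**Step 5**
Reactants: 8 1-{4-[2-(benzyloxy)-4,6-dimethoxyphenoxy]phenyl}octane-1,3,5,7-tetrone
Product: 10 methyl 9-{4-[2-(benzyloxy)-4,6-dimethoxyphenoxy]phenyl}-3,5,7,9-tetraoxononanoate, via tetraketo acid 9 (not isolated)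
Conditions: LiN(i-Pr)2 (4.5 equiv), THF, −78 to 0 °C; CO2, −78 °C; cold dil. HCl, Et2O extraction; then TMSCHN2, PhMe/MeOH, 0 °C
Reagents that add atoms: carbon dioxide, O=C=O; (trimethylsilyl)diazomethane, C[Si](C)(C)C=[N+]=[N-]
Why: Carboxylation of the tetraanion at its terminal methyl carbanion, followed by immediate cold esterification of the crude β-keto acid with the diazoalkane before it can lose CO2, should deliver the polyketo ester.

**Step 6**
Reactants: 10 methyl 9-{4-[2-(benzyloxy)-4,6-dimethoxyphenoxy]phenyl}-3,5,7,9-tetraoxononanoate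
Product: 11 1-{4-[2-(benzyloxy)-4,6-dimethoxyphenoxy]phenyl}-3-(2,4,6-trihydroxyphenyl)propane-1,3-dione
Conditions: Mg(OMe)2 (5 equiv), MeOH, rt to 45 °C; cold 1 M HCl to pH 4
Reagents that add atoms: none
Why: Mg(OMe)2 should convert the β-dicarbonyl units into a magnesium-chelated polyenolate, whose carbon C6 (flanked by the C5 and C7 carbonyls) adds to the ester carbonyl C1; loss of methoxide gives a cyclohexane-1,3,5-trione that tautomerises to the aromatic phloroglucinol, the new C6–C1 bond being C4a–C8a of flavone unit 1. The closest known reaction is the base-mediated intramolecular Claisen (Dieckmann-type) cyclisation of 3,5,7-triketo esters to acylphloroglucinols, the laboratory counterpart of the chalcone synthase ring closure. Ring A closes in a 6-exo-trig mode, the ester C=O lying outside the forming six-membered ring, and no stereocentre is created. The step needs chemoselectivity for Claisen closure over aldol closure (C2 onto C7, C4 onto C9, C8 onto C3) and over lactonisation to a 4-hydroxy-2-pyranone. This should be secured by keeping C1 as a methyl ester in a water-free medium, so that it remains the only carbonyl with a leaving group, by full enolisation of the ketones under excess chelating base, which removes them as aldol acceptors, and by the electron-rich 4-aryloxyphenyl group, which makes the C9 ketone the poorest electrophile. Aromatisation makes the closure irreversible, and because the new ring is symmetric about the acyl carbon, either ortho hydroxyl can later close ring C to the same flavone.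

**Step 7**
Reactants: 11 1-{4-[2-(benzyloxy)-4,6-dimethoxyphenoxy]phenyl}-3-(2,4,6-trihydroxyphenyl)propane-1,3-dione
Product: 12 2-{4-[2-(benzyloxy)-4,6-dimethoxyphenoxy]phenyl}-5,7-dihydroxy-4H-chromen-4-one
Conditions: cat. H2SO4, AcOH, 60 °C
Reagents that add atoms: none
Why: Acid-catalysed cyclodehydration (the closing stage of a Baker–Venkataraman flavone synthesis) should add an ortho hydroxyl to the aryl ketone carbon and expel water, under conditions mild enough to keep the benzyl ether.

**Step 8**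
Reactants: 12 2-{4-[2-(benzyloxy)-4,6-dimethoxyphenoxy]phenyl}-5,7-dihydroxy-4H-chromen-4-one
Product: 13 2-{4-[2-(benzyloxy)-4,6-dimethoxyphenoxy]phenyl}-5,7-dimethoxy-4H-chromen-4-one
Conditions: Me2SO4 (excess), K2CO3, acetone, reflux
Reagents that add atoms: dimethyl sulfate, COS(=O)(=O)OC
Why: Williamson methylation with excess reagent and prolonged reflux should cap both phenols, including the hydrogen-bonded 5-hydroxyl, so that unit 1 is inert in the later acylation chemistry.

**Step 9**
Reactants: 13 2-{4-[2-(benzyloxy)-4,6-dimethoxyphenoxy]phenyl}-5,7-dimethoxy-4H-chromen-4-one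
Product: 14 2-[4-(2-hydroxy-4,6-dimethoxyphenoxy)phenyl]-5,7-dimethoxy-4H-chromen-4-one
Conditions: H2 (1 atm), 10% Pd/C, THF/MeOH, rt
Reagents that add atoms: none
Why: Catalytic hydrogenolysis of the benzyl aryl ether should unmask the single phenol at the position fixed in step 1, the chromone C2=C3 bond being unreactive at atmospheric pressure.

**Step 10**
Reactants: 14 2-[4-(2-hydroxy-4,6-dimethoxyphenoxy)phenyl]-5,7-dimethoxy-4H-chromen-4-one
Product: 15 2-[4-(3-acetyl-2-hydroxy-4,6-dimethoxyphenoxy)phenyl]-5,7-dimethoxy-4H-chromen-4-one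
Conditions: Ac2O, BF3·OEt2, 80 °C; then aq. MeOH, 60 °C
Reagents that add atoms: acetic anhydride, CC(=O)OC(C)=O
Why: Friedel–Crafts (Fries-type) acetylation under BF3 should settle the acyl group ortho to the free hydroxyl as a boron chelate, in preference to the more hindered, non-chelating carbon between the two methoxy groups, while the carbonyl-deactivated ring A of unit 1 stays out.

**Step 11**
Reactants: 15 2-[4-(3-acetyl-2-hydroxy-4,6-dimethoxyphenoxy)phenyl]-5,7-dimethoxy-4H-chromen-4-one; 16 4-methoxybenzoyl chloride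
Product: 18 8-[4-(5,7-dimethoxy-4-oxo-4H-chromen-2-yl)phenoxy]-5,7-dimethoxy-2-(4-methoxyphenyl)-4H-chromen-4-one, via diketone 17 (not isolated)
Conditions: LiN(SiMe3)2 (3.5 equiv), THF, −78 to −10 °C; 16, −78 °C to rt; aq. NH4Cl; then cat. H2SO4, AcOH, 95 °C
Reagents that add atoms: none
Why: C-aroylation of the lithium enolate of the phenoxide–enolate dianion (the one-flask variant of the Baker–Venkataraman sequence) should give the 1,3-diketone, and acid cyclodehydration onto the only ortho hydroxyl can give only the 8-aryloxy flavone.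

**Step 12**
Reactants: 18 8-[4-(5,7-dimethoxy-4-oxo-4H-chromen-2-yl)phenoxy]-5,7-dimethoxy-2-(4-methoxyphenyl)-4H-chromen-4-one
Product: 19 lanaroflavone, 8-[4-(5,7-dihydroxy-4-oxo-4H-chromen-2-yl)phenoxy]-5,7-dihydroxy-2-(4-hydroxyphenyl)-4H-chromen-4-one
Conditions: BBr3 (15 equiv), CH2Cl2, −78 °C to rt; MeOH, then H2O
Reagents that add atoms: none
Why: Lewis-acid ether cleavage (bromide attack on each boron-activated O-methyl group) should remove all five methyl ethers, while the diaryl ether has no alkyl C–O bond to break and the cold, non-aqueous medium avoids Wessely–Moser isomerisation of the 8-aryloxy flavone.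

**Compound list**

1 | 2-hydroxy-4,6-dimethoxybenzaldehyde | COc1cc(O)c(C=O)c(OC)c1 | starting material
2 | 2-(benzyloxy)-4,6-dimethoxybenzaldehyde | COc1cc(OCc2ccccc2)c(C=O)c(OC)c1 | intermediate
3 | 2-(benzyloxy)-4,6-dimethoxyphenyl formate | COc1cc(OCc2ccccc2)c(OC=O)c(OC)c1 | intermediate
4 | 2-(benzyloxy)-4,6-dimethoxyphenol | COc1cc(OCc2ccccc2)c(O)c(OC)c1 | intermediate
5 | methyl 4-fluorobenzoate | COC(=O)c1ccc(F)cc1 | starting material
6 | methyl 4-[2-(benzyloxy)-4,6-dimethoxyphenoxy]benzoate | COC(=O)c1ccc(Oc2c(OCc3ccccc3)cc(OC)cc2OC)cc1 | intermediate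
7 | heptane-2,4,6-trione | CC(=O)CC(=O)CC(C)=O | starting material
8 | 1-{4-[2-(benzyloxy)-4,6-dimethoxyphenoxy]phenyl}octane-1,3,5,7-tetrone | CC(=O)CC(=O)CC(=O)CC(=O)c1ccc(Oc2c(OCc3ccccc3)cc(OC)cc2OC)cc1 | intermediate
9 | 9-{4-[2-(benzyloxy)-4,6-dimethoxyphenoxy]phenyl}-3,5,7,9-tetraoxononanoic acid | OC(=O)CC(=O)CC(=O)CC(=O)CC(=O)c1ccc(Oc2c(OCc3ccccc3)cc(OC)cc2OC)cc1 | intermediate
10 | methyl 9-{4-[2-(benzyloxy)-4,6-dimethoxyphenoxy]phenyl}-3,5,7,9-tetraoxononanoate | COC(=O)CC(=O)CC(=O)CC(=O)CC(=O)c1ccc(Oc2c(OCc3ccccc3)cc(OC)cc2OC)cc1 | intermediate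
11 | 1-{4-[2-(benzyloxy)-4,6-dimethoxyphenoxy]phenyl}-3-(2,4,6-trihydroxyphenyl)propane-1,3-dione | O=C(CC(=O)c1c(O)cc(O)cc1O)c1ccc(Oc2c(OCc3ccccc3)cc(OC)cc2OC)cc1 | intermediate
12 | 2-{4-[2-(benzyloxy)-4,6-dimethoxyphenoxy]phenyl}-5,7-dihydroxy-4H-chromen-4-one | O=c1cc(-c2ccc(Oc3c(OCc4ccccc4)cc(OC)cc3OC)cc2)oc2cc(O)cc(O)c12 | intermediate
13 | 2-{4-[2-(benzyloxy)-4,6-dimethoxyphenoxy]phenyl}-5,7-dimethoxy-4H-chromen-4-one | O=c1cc(-c2ccc(Oc3c(OCc4ccccc4)cc(OC)cc3OC)cc2)oc2cc(OC)cc(OC)c12 | intermediate
14 | 2-[4-(2-hydroxy-4,6-dimethoxyphenoxy)phenyl]-5,7-dimethoxy-4H-chromen-4-one | O=c1cc(-c2ccc(Oc3c(O)cc(OC)cc3OC)cc2)oc2cc(OC)cc(OC)c12 | intermediate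
15 | 2-[4-(3-acetyl-2-hydroxy-4,6-dimethoxyphenoxy)phenyl]-5,7-dimethoxy-4H-chromen-4-one | O=c1cc(-c2ccc(Oc3c(O)c(C(C)=O)c(OC)cc3OC)cc2)oc2cc(OC)cc(OC)c12 | intermediate
16 | 4-methoxybenzoyl chloride | COc1ccc(cc1)C(Cl)=O | starting material
17 | 1-{3-[4-(5,7-dimethoxy-4-oxo-4H-chromen-2-yl)phenoxy]-2-hydroxy-4,6-dimethoxyphenyl}-3-(4-methoxyphenyl)propane-1,3-dione | O=c1cc(-c2ccc(Oc3c(O)c(C(=O)CC(=O)c4ccc(OC)cc4)c(OC)cc3OC)cc2)oc2cc(OC)cc(OC)c12 | intermediate
18 | 8-[4-(5,7-dimethoxy-4-oxo-4H-chromen-2-yl)phenoxy]-5,7-dimethoxy-2-(4-methoxyphenyl)-4H-chromen-4-one | COc1ccc(cc1)-c1cc(=O)c2c(OC)cc(OC)c(Oc3ccc(cc3)-c3cc(=O)c4c(OC)cc(OC)cc4o3)c2o1 | intermediate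
19 | lanaroflavone, 8-[4-(5,7-dihydroxy-4-oxo-4H-chromen-2-yl)phenoxy]-5,7-dihydroxy-2-(4-hydroxyphenyl)-4H-chromen-4-one | O=c1cc(-c2ccc(Oc3c(O)cc(O)c4c(=O)cc(-c5ccc(O)cc5)oc34)cc2)oc2cc(O)cc(O)c12 | target

**Step count and risk**

Total step count: 12. Longest linear sequence: 12 steps (1 to 19); compounds 5, 7 and 16 are bought and enter directly.

Steps most likely to fail:

1. Step 6. The chain may close the wrong way: aldol attack of C2 on the C7 carbonyl or of C4 on C9, or lactonisation of the C5 enol onto the ester, could outrun the Claisen closure. The fallback buys ring A ready-made instead of building it. Setting out from 6, a crossed Claisen condensation with commercial 2-hydroxy-4,6-dimethoxyacetophenone (LiN(SiMe3)2, THF, −78 °C to reflux) would give 1-{4-[2-(benzyloxy)-4,6-dimethoxyphenoxy]phenyl}-3-(2-hydroxy-4,6-dimethoxyphenyl)propane-1,3-dione F1. Cyclodehydration (cat. H2SO4, AcOH, 60 °C) would then come back to the route at 13.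

2. Step 5. The tetraketone polyanion may condense with itself before it is carboxylated, and the β-keto acid may lose CO2 during work-up. The fallback assembles the chain in the reverse order. Setting out from 6 and 7, the trianion of 7 (LiN(i-Pr)2, THF, 0 °C) would be carboxylated with CO2 to 3,5,7-trioxooctanoic acid F2 and esterified with TMSCHN2 to methyl 3,5,7-trioxooctanoate F3. The tetraanion of F3 (LiN(i-Pr)2, 4 equiv; F3 in twofold excess) would then be aroylated at its terminal methyl carbanion with 6. This comes back to the route at 10 without passing through 8 or 9.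

3. Step 10. Acylation may go para to the hydroxyl, at the carbon between the two methoxy groups, instead of ortho. The fallback makes the ring closure itself deliver the acyl carbon. Setting out from 14, conjugate addition of the phenol to ethyl 3-(4-methoxyphenyl)prop-2-ynoate (CCOC(=O)C#Cc1ccc(OC)cc1; K2CO3, DMF, 80 °C) would give ethyl (2Z)-3-{2-[4-(5,7-dimethoxy-4-oxo-4H-chromen-2-yl)phenoxy]-3,5-dimethoxyphenoxy}-3-(4-methoxyphenyl)prop-2-enoate F4. Either alkene isomer would serve, since the double bond should equilibrate in acid. Saponification (LiOH, THF/H2O, rt) would give (2Z)-3-{2-[4-(5,7-dimethoxy-4-oxo-4H-chromen-2-yl)phenoxy]-3,5-dimethoxyphenoxy}-3-(4-methoxyphenyl)prop-2-enoic acid F5. Intramolecular Friedel–Crafts acylation in Eaton's reagent (P2O5 in MeSO3H, 60 °C; a Ruhemann-type flavone synthesis) can reach only the carbon ortho to the ether oxygen and would come back at 18, bypassing 15 and 17.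

**Further compounds**

F1 | step 6 | 1-{4-[2-(benzyloxy)-4,6-dimethoxyphenoxy]phenyl}-3-(2-hydroxy-4,6-dimethoxyphenyl)propane-1,3-dione | COc1cc(O)c(C(=O)CC(=O)c2ccc(Oc3c(OCc4ccccc4)cc(OC)cc3OC)cc2)c(OC)c1
F2 | step 5 | 3,5,7-trioxooctanoic acid | CC(=O)CC(=O)CC(=O)CC(O)=O
F3 | step 5 | methyl 3,5,7-trioxooctanoate | COC(=O)CC(=O)CC(=O)CC(C)=O
F4 | step 10 | ethyl (2Z)-3-{2-[4-(5,7-dimethoxy-4-oxo-4H-chromen-2-yl)phenoxy]-3,5-dimethoxyphenoxy}-3-(4-methoxyphenyl)prop-2-enoate | CCOC(=O)/C=C(\Oc1cc(OC)cc(OC)c1Oc1ccc(cc1)-c1cc(=O)c2c(OC)cc(OC)cc2o1)c1ccc(OC)cc1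
F5 | step 10 | (2Z)-3-{2-[4-(5,7-dimethoxy-4-oxo-4H-chromen-2-yl)phenoxy]-3,5-dimethoxyphenoxy}-3-(4-methoxyphenyl)prop-2-enoic acid | OC(=O)/C=C(\Oc1cc(OC)cc(OC)c1Oc1ccc(cc1)-c1cc(=O)c2c(OC)cc(OC)cc2o1)c1ccc(OC)cc1
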